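**Plan**

1. Locants: in the 2,3-dihydro-1,4-benzodioxine, O-1 joins C-2 (carboxyl carbon) to C-8a, O-4 joins C-3 (aryl carbon) to C-4a, and the cinnamate sits on C-7. Retrosynthetic cuts, in order: the C-7–vinyl bond (Heck), which frees the (R)-aryllactate acrylate; the two cis hydrogens on C-2/C-3 (back to the flat 1,4-benzodioxine); then O-1–C-8a and C-2–C-3 together.
2. Enabling feature: in the dioxane ring, O-1–C-2–CO2H is a glyoxylate unit and C-3 (bound to O-4 and the guaiacyl ring) is an aldehyde-level carbon. With H-3 replaced by a sulfonyl group, C-3 becomes a carbanion and later carries a leaving group; the iodine on C-8a, ortho to O-4, lies five atoms from the aldolate oxygen.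
3. Forward order: the sulfone is built from vanillyl alcohol and 4-bromo-2-iodophenol; the dioxine ring closes in one flask (aldol addition, copper O-arylation, loss of sulfinate); the ester is saponified and C-2=C-3 hydrogenated; the lactate acrylate is joined by a Heck reaction; acid removes two MOM groups and one tert-butyl ester.
4. Stereochemistry: C-2 and C-3 (cis, both R) arise together from enantioselective syn hydrogenation of the tetrasubstituted enediol-diether double bond; the lactate centre (R) comes from methyl (R)-glycidate; the E alkene comes from the Heck reaction.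
5. From the hydrogenation onwards C-2 carries a free carboxyl (a carboxylate under basic conditions) and the 4-hydroxyl of the C-3 aryl group stays masked, so neither enolisation at C-2 nor quinone-methide opening at C-3 can turn cis into trans.

Key step: step 5

Remark: the SMILES is read as the 2,3-cis acid (2R,3R; H-2 and H-3 on the same face) with an (R)-lactate centre, i.e. the less stable ring diastereomer.

**Route**

Step 1
Reactants: 1 4-(hydroxymethyl)-2-methoxyphenol (vanillyl alcohol)
Product: 2 2-methoxy-4-{[(4-methylphenyl)sulfanyl]methyl}phenol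
Conditions: 4-MeC6H4SH (1.1 equiv), TsOH·H2O (5 mol%), toluene, 60 °C
Reagents that add atoms: 4-methylbenzenethiol, Cc1ccc(S)cc1
Why: the p-hydroxybenzylic alcohol ionises under acid to a quinone-methide-like cation that the thiol captures at carbon (acid-catalysed SN1 thioetherification).

Step 2
Reactants: 2 2-methoxy-4-{[(4-methylphenyl)sulfanyl]methyl}phenol
Product: 3 2-methoxy-1-(methoxymethoxy)-4-{[(4-methylphenyl)sulfanyl]methyl}benzene
Conditions: MOMCl, iPr2NEt, CH2Cl2, 0 °C to rt
Reagents that add atoms: chloromethyl methyl ether, COCCl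
Why: Williamson-type O-alkylation of the phenol; the MOM ether should survive amide base, copper, hydrogenation and Heck conditions and leave with acid at the end.

Step 3
Reactants: 3 2-methoxy-1-(methoxymethoxy)-4-{[(4-methylphenyl)sulfanyl]methyl}benzene; 4 4-bromo-2-iodophenol
Product: 6 4-bromo-2-iodo-1-{[3-methoxy-4-(methoxymethoxy)phenyl][(4-methylphenyl)sulfanyl]methoxy}benzene (racemic), via α-chloro sulfide 5 (not isolated)
Conditions: NCS, CH2Cl2, 0 °C; then 4, iPr2NEt, 0 °C to rt
Reagents that add atoms: none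
Why: Pummerer-type α-chlorination of the benzyl sulfide gives 5, whose thionium ion is captured by the phenol oxygen (SN1 O-alkylation, as in methylthiomethyl ether formation); the new centre is racemic and is erased in step 5.

Step 4
Reactants: 6 4-bromo-2-iodo-1-{[3-methoxy-4-(methoxymethoxy)phenyl][(4-methylphenyl)sulfanyl]methoxy}benzene
Product: 7 4-bromo-2-iodo-1-{[3-methoxy-4-(methoxymethoxy)phenyl](4-methylbenzenesulfonyl)methoxy}benzene (racemic)
Conditions: mCPBA (2.2 equiv), NaHCO3, CH2Cl2, 0 °C
Reagents that add atoms: 3-chloroperoxybenzoic acid, O=C(OO)c1cccc(Cl)c1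
Why: chemoselective oxidation of sulfide to sulfone at sulfur, buffered so that the acetal-like carbon should not ionise; the aryl halides and the MOM ether are inert to the peracid at this temperature.

Step 5
Reactants: 7 4-bromo-2-iodo-1-{[3-methoxy-4-(methoxymethoxy)phenyl](4-methylbenzenesulfonyl)methoxy}benzene; 8 ethyl glyoxylate
Product: 11 ethyl 7-bromo-3-[3-methoxy-4-(methoxymethoxy)phenyl]-1,4-benzodioxine-2-carboxylate, via lithium aldolate 9 (not isolated), via sulfonyl benzodioxane 10 (not isolated)
Conditions: LiN(SiMe3)2, THF, −78 °C; 8; then CuI (10 mol%), 1,10-phenanthroline (20 mol%), Cs2CO3 (2 equiv), toluene, 80 °C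
Reagents that add atoms: none
Why: Proposed new method: LiN(SiMe3)2 turns 7 into a sulfonyl-stabilised α-aryloxybenzyl carbanion, an acyl-anion equivalent of the C-3 aldehyde carbon, which adds to the aldehyde of 8 and makes the C-2–C-3 bond; monovalent copper then takes up the alkoxide 9, inserts into the C–I bond five atoms away and closes O-1–C-8a by reductive elimination from trivalent copper (10), after which carbonate removes the acidic H-2 and expels toluenesulfinate to leave the C-2=C-3 double bond of 11. The closest known reaction types are the addition of lithiated α-alkoxy sulfones to aldehydes with later loss of sulfinate to an enol ether, and the copper-catalysed intramolecular O-arylation of alkoxides and enolates by ortho-halo aryl ethers that gives 1,4-benzodioxanes and benzofurans; their union with a glyoxylate into a formal [4+2] annulation is what has not been shown. The dioxine ring closes in a 6-exo-trig sense at the iodine-bearing ring carbon. No stereocentre is kept: the centres of 9 and 10 are erased by the elimination, which is why racemic 7 serves and why the configuration is left to step 7. Should sulfinate leave before the copper step, the α-keto-ester enolate so formed carries the same oxygen and cyclises to the same product, so both orders converge. The step needs C–I over C–Br selectivity (weaker C–I bond and intramolecular delivery), ring closure faster than retro-aldol (the C–O coupling is irreversible) and loss of sulfinate in preference to the ring aryloxide from the C-2 anion (sulfinate is by far the better leaving group).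

Step 6
Reactants: 11 ethyl 7-bromo-3-[3-methoxy-4-(methoxymethoxy)phenyl]-1,4-benzodioxine-2-carboxylate
Product: 12 7-bromo-3-[3-methoxy-4-(methoxymethoxy)phenyl]-1,4-benzodioxine-2-carboxylic acid
Conditions: LiOH, THF/H2O, rt; then 1 M HCl to pH 3, 0 °C
Reagents that add atoms: lithium hydroxide, [Li+].[OH-]
Why: saponification (BAc2) is done on the flat enol-ether ester, which has no stereocentre to lose, because the later cis compound would not tolerate hydroxide as an ester.

Step 7
Reactants: 12 7-bromo-3-[3-methoxy-4-(methoxymethoxy)phenyl]-1,4-benzodioxine-2-carboxylic acid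
Product: 13 (2R,3R)-7-bromo-3-[3-methoxy-4-(methoxymethoxy)phenyl]-2,3-dihydro-1,4-benzodioxine-2-carboxylic acid (2,3-cis)
Conditions: H2 (10 bar), [Ir(cod)(L*)]{B[3,5-(CF3)2C6H3]4} (1 mol%; L* = chiral spirobiindane phosphine–oxazoline), Et3N (0.5 equiv), MeOH, 40 °C
Reagents that add atoms: none
Why: the carboxylate binds iridium and both hydrogens are delivered to one face of the tetrasubstituted C-2=C-3 bond, so the cis relation follows from syn addition and the (2R,3R) sense from the ligand antipode (the mirror-image ligand is taken if the first one gives the 2S,3S acid); the reaction type is the asymmetric hydrogenation of α-aryloxy α,β-unsaturated carboxylic acids with chiral iridium P,N catalysts.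

Step 8
Reactants: 14 4-bromo-2-methoxyphenol
Product: 15 4-bromo-2-methoxy-1-(methoxymethoxy)benzene
Conditions: MOMCl, iPr2NEt, CH2Cl2, 0 °C to rt
Reagents that add atoms: chloromethyl methyl ether, COCCl
Why: Williamson-type O-alkylation gives a phenol mask that tolerates the Grignard reagent of step 9 and leaves with the other acid-labile groups in step 14.

Step 9
Reactants: 15 4-bromo-2-methoxy-1-(methoxymethoxy)benzene; 16 methyl (2R)-oxirane-2-carboxylate
Product: 18 methyl (2R)-2-hydroxy-3-[3-methoxy-4-(methoxymethoxy)phenyl]propanoate, via aryl Grignard reagent 17 (not isolated)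
Conditions: Mg, THF, 40 °C; then CuI (10 mol%), 16, THF, −40 °C; aq. NH4Cl
Reagents that add atoms: none
Why: copper-catalysed SN2 opening of the epoxide by the aryl Grignard reagent at the CH2 carbon should outrun attack on the ester at −40 °C and leaves the oxygen-bearing stereocentre untouched, so the (R) configuration of 16 is carried into 18.

Step 10
Reactants: 18 methyl (2R)-2-hydroxy-3-[3-methoxy-4-(methoxymethoxy)phenyl]propanoate
Product: 19 (2R)-2-hydroxy-3-[3-methoxy-4-(methoxymethoxy)phenyl]propanoic acid
Conditions: LiOH, THF/H2O, 0 °C; then 1 M HCl to pH 3, 0 °C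
Reagents that add atoms: lithium hydroxide, [Li+].[OH-]
Why: saponification of an α-hydroxy ester (BAc2) should not touch the stereocentre, whose α-hydrogen is not acidic once the carboxylate has formed.

Step 11
Reactants: 19 (2R)-2-hydroxy-3-[3-methoxy-4-(methoxymethoxy)phenyl]propanoic acid
Product: 20 tert-butyl (2R)-2-hydroxy-3-[3-methoxy-4-(methoxymethoxy)phenyl]propanoate
Conditions: Me2NCH(Ot-Bu)2, toluene, 80 °C
Reagents that add atoms: N,N-dimethylformamide di-tert-butyl acetal, CN(C)C(OC(C)(C)C)OC(C)(C)C
Why: the formamide acetal alkylates the carboxylate oxygen with a tert-butyl cation equivalent and leaves the secondary alcohol free (O-alkylative esterification).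

Step 12
Reactants: 20 tert-butyl (2R)-2-hydroxy-3-[3-methoxy-4-(methoxymethoxy)phenyl]propanoate
Product: 21 tert-butyl (2R)-3-[3-methoxy-4-(methoxymethoxy)phenyl]-2-(prop-2-enoyloxy)propanoate
Conditions: CH2=CHCOCl, Et3N, DMAP (cat.), CH2Cl2, −20 °C
Reagents that add atoms: acryloyl chloride, C=CC(Cl)=O
Why: acylation of the secondary alcohol by the acid chloride (nucleophilic acyl substitution) at low temperature should not epimerise the α-acyloxy ester.

Step 13
Reactants: 13 (2R,3R)-7-bromo-3-[3-methoxy-4-(methoxymethoxy)phenyl]-2,3-dihydro-1,4-benzodioxine-2-carboxylic acid; 21 tert-butyl (2R)-3-[3-methoxy-4-(methoxymethoxy)phenyl]-2-(prop-2-enoyloxy)propanoate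
Product: 22 (2R,3R)-7-[(1E)-3-({(2R)-1-tert-butoxy-3-[3-methoxy-4-(methoxymethoxy)phenyl]-1-oxopropan-2-yl}oxy)-3-oxoprop-1-en-1-yl]-3-[3-methoxy-4-(methoxymethoxy)phenyl]-2,3-dihydro-1,4-benzodioxine-2-carboxylic acid
Conditions: Pd(OAc)2 (5 mol%), P(o-tol)3 (15 mol%), Et3N (3 equiv), DMF, 90 °C; aq. citric acid work-up
Reagents that add atoms: none
Why: Mizoroki–Heck reaction (oxidative addition of zerovalent palladium into C–Br, syn insertion of the acrylate, syn β-hydride elimination) should give the E alkene, and the C-2 carboxyl is present as a triethylammonium carboxylate that cannot enolise, so the cis ring is not at risk from the amine base.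

Step 14
Reactants: 22 (2R,3R)-7-[(1E)-3-({(2R)-1-tert-butoxy-3-[3-methoxy-4-(methoxymethoxy)phenyl]-1-oxopropan-2-yl}oxy)-3-oxoprop-1-en-1-yl]-3-[3-methoxy-4-(methoxymethoxy)phenyl]-2,3-dihydro-1,4-benzodioxine-2-carboxylic acid
Product: 23 (2R,3R)-7-[(1E)-3-{[(1R)-1-carboxy-2-(4-hydroxy-3-methoxyphenyl)ethyl]oxy}-3-oxoprop-1-en-1-yl]-3-(4-hydroxy-3-methoxyphenyl)-2,3-dihydro-1,4-benzodioxine-2-carboxylic acid (CNP0171229.1)
Conditions: TFA/CH2Cl2/H2O (45:50:5), 0 °C to rt
Reagents that add atoms: none
Why: acidolysis should cleave both aryl MOM acetals and the tert-butyl ester (AAL1) while the cinnamate ester stays, and no base is used; the benzylic C-3–O-4 bond should resist ionisation because the adjacent C-2 carries two electron-withdrawing groups.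

**Compound list**

1 | 4-(hydroxymethyl)-2-methoxyphenol | COc1cc(CO)ccc1O | starting material
2 | 2-methoxy-4-{[(4-methylphenyl)sulfanyl]methyl}phenol | COc1cc(CSc2ccc(C)cc2)ccc1O | intermediate
3 | 2-methoxy-1-(methoxymethoxy)-4-{[(4-methylphenyl)sulfanyl]methyl}benzene | COCOc1ccc(CSc2ccc(C)cc2)cc1OC | intermediate
4 | 4-bromo-2-iodophenol | Oc1ccc(Br)cc1I | starting material
5 | 4-{chloro[(4-methylphenyl)sulfanyl]methyl}-2-methoxy-1-(methoxymethoxy)benzene (racemic; not isolated) | COCOc1ccc(C(Cl)Sc2ccc(C)cc2)cc1OC | intermediate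
6 | 4-bromo-2-iodo-1-{[3-methoxy-4-(methoxymethoxy)phenyl][(4-methylphenyl)sulfanyl]methoxy}benzene (racemic) | COCOc1ccc(C(Oc2ccc(Br)cc2I)Sc2ccc(C)cc2)cc1OC | intermediate
7 | 4-bromo-2-iodo-1-{[3-methoxy-4-(methoxymethoxy)phenyl](4-methylbenzenesulfonyl)methoxy}benzene (racemic) | COCOc1ccc(C(Oc2ccc(Br)cc2I)S(=O)(=O)c2ccc(C)cc2)cc1OC | intermediate
8 | ethyl glyoxylate (ethyl 2-oxoacetate) | CCOC(=O)C=O | starting material
9 | lithium alkoxide of ethyl 3-(4-bromo-2-iodophenoxy)-2-hydroxy-3-[3-methoxy-4-(methoxymethoxy)phenyl]-3-(4-methylbenzenesulfonyl)propanoate (diastereomer mixture; not isolated) | CCOC(=O)C([O-])C(Oc1ccc(Br)cc1I)(c1ccc(OCOC)c(OC)c1)S(=O)(=O)c1ccc(C)cc1.[Li+] | intermediate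
10 | ethyl 7-bromo-3-[3-methoxy-4-(methoxymethoxy)phenyl]-3-(4-methylbenzenesulfonyl)-2,3-dihydro-1,4-benzodioxine-2-carboxylate (diastereomer mixture; not isolated) | CCOC(=O)C1Oc2cc(Br)ccc2OC1(c1ccc(OCOC)c(OC)c1)S(=O)(=O)c1ccc(C)cc1 | intermediate
11 | ethyl 7-bromo-3-[3-methoxy-4-(methoxymethoxy)phenyl]-1,4-benzodioxine-2-carboxylate | CCOC(=O)C1=C(c2ccc(OCOC)c(OC)c2)Oc2ccc(Br)cc2O1 | intermediate
12 | 7-bromo-3-[3-methoxy-4-(methoxymethoxy)phenyl]-1,4-benzodioxine-2-carboxylic acid | OC(=O)C1=C(c2ccc(OCOC)c(OC)c2)Oc2ccc(Br)cc2O1 | intermediate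
13 | (2R,3R)-7-bromo-3-[3-methoxy-4-(methoxymethoxy)phenyl]-2,3-dihydro-1,4-benzodioxine-2-carboxylic acid (cis) | OC(=O)[C@@H]1Oc2cc(Br)ccc2O[C@@H]1c1ccc(OCOC)c(OC)c1 | intermediate
14 | 4-bromo-2-methoxyphenol | COc1cc(Br)ccc1O | starting material
15 | 4-bromo-2-methoxy-1-(methoxymethoxy)benzene | COCOc1ccc(Br)cc1OC | intermediate
16 | methyl (2R)-oxirane-2-carboxylate | COC(=O)[C@H]1CO1 | starting material
17 | bromo[3-methoxy-4-(methoxymethoxy)phenyl]magnesium (not isolated) | COCOc1ccc([Mg]Br)cc1OC | intermediate
18 | methyl (2R)-2-hydroxy-3-[3-methoxy-4-(methoxymethoxy)phenyl]propanoate | COC(=O)[C@H](O)Cc1ccc(OCOC)c(OC)c1 | intermediate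
19 | (2R)-2-hydroxy-3-[3-methoxy-4-(methoxymethoxy)phenyl]propanoic acid | OC(=O)[C@H](O)Cc1ccc(OCOC)c(OC)c1 | intermediate
20 | tert-butyl (2R)-2-hydroxy-3-[3-methoxy-4-(methoxymethoxy)phenyl]propanoate | CC(C)(C)OC(=O)[C@H](O)Cc1ccc(OCOC)c(OC)c1 | intermediate
21 | tert-butyl (2R)-3-[3-methoxy-4-(methoxymethoxy)phenyl]-2-(prop-2-enoyloxy)propanoate | CC(C)(C)OC(=O)[C@H](OC(=O)C=C)Cc1ccc(OCOC)c(OC)c1 | intermediate
22 | (2R,3R)-7-[(1E)-3-({(2R)-1-tert-butoxy-3-[3-methoxy-4-(methoxymethoxy)phenyl]-1-oxopropan-2-yl}oxy)-3-oxoprop-1-en-1-yl]-3-[3-methoxy-4-(methoxymethoxy)phenyl]-2,3-dihydro-1,4-benzodioxine-2-carboxylic acid | COCOc1ccc(C[C@@H](OC(=O)/C=C/c2ccc3c(c2)O[C@@H](C(=O)O)[C@@H](c2ccc(OCOC)c(OC)c2)O3)C(=O)OC(C)(C)C)cc1OC | intermediate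
23 | (2R,3R)-7-[(1E)-3-{[(1R)-1-carboxy-2-(4-hydroxy-3-methoxyphenyl)ethyl]oxy}-3-oxoprop-1-en-1-yl]-3-(4-hydroxy-3-methoxyphenyl)-2,3-dihydro-1,4-benzodioxine-2-carboxylic acid | COc1cc(C[C@@H](OC(=O)/C=C/c2ccc3c(c2)O[C@@H](C(=O)O)[C@@H](c2ccc(O)c(OC)c2)O3)C(=O)O)ccc1O | target

**Count and risks**

Total number of steps: 14. Longest linear sequence: 9 steps (steps 1 to 7, 13 and 14).

Steps most likely to fail:

1. Step 5 (proposed new method). What may go wrong: reversal of the aldol addition and base-induced decay of the glyoxylate before the ring closes; ionisation of sulfinate from the aldolate with epoxide formation and scrambling of the skeleton; sluggish C–O coupling at the crowded alkoxide. Fallback with known reactions, from 7 back to 11: the lithiated sulfone (LiN(SiMe3)2, THF, −78 °C) is C-acylated with ethyl chlorooxoacetate to the keto sulfone ethyl 3-(4-bromo-2-iodophenoxy)-3-[3-methoxy-4-(methoxymethoxy)phenyl]-3-(4-methylbenzenesulfonyl)-2-oxopropanoate F1. Reductive desulfonylation of this β-keto sulfone (SmI2, THF/MeOH, −78 °C) gives the α-keto ester ethyl 3-(4-bromo-2-iodophenoxy)-3-[3-methoxy-4-(methoxymethoxy)phenyl]-2-oxopropanoate F2. Copper-catalysed intramolecular O-arylation of its enolate (CuI, 1,10-phenanthroline, Cs2CO3, toluene, 90 °C) then gives 11. The C-2–C-3 bond and the O-1–C-8a bond are here made in separate, individually precedented steps.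

2. Step 7. What may go wrong: low turnover on the tetrasubstituted, doubly oxygenated double bond; poor facial discrimination by the chiral catalyst. Fallback from 12 back to 13: hydrogenation with the achiral complex [Ir(cod)(PCy3)(py)]PF6 (H2, CH2Cl2, rt), which also adds both hydrogens to one face, gives the racemic cis acid rac-(2R,3R)-7-bromo-3-[3-methoxy-4-(methoxymethoxy)phenyl]-2,3-dihydro-1,4-benzodioxine-2-carboxylic acid F3. Classical resolution follows by crystallisation of the diastereomeric salt 1-phenylethan-1-aminium (2R,3R)-7-bromo-3-[3-methoxy-4-(methoxymethoxy)phenyl]-2,3-dihydro-1,4-benzodioxine-2-carboxylate F4 (using the enantiomer of the amine whose salt with the 2R,3R acid is the less soluble one). Cold dilute HCl releases 13.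

3. Step 13. What may go wrong: slow oxidative addition into the electron-rich aryl bromide at a temperature the acrylate tolerates; polymerisation of 21; erosion of the cis ring if the carboxylate is not maintained. Fallback from 13 back to 22: Suzuki–Miyaura vinylation (potassium vinyltrifluoroborate, PdCl2(dppf), Et3N, n-PrOH/H2O, 80 °C) gives the styrene (2R,3R)-7-ethenyl-3-[3-methoxy-4-(methoxymethoxy)phenyl]-2,3-dihydro-1,4-benzodioxine-2-carboxylic acid F5. Cross-metathesis of this with acrylate 21 (second-generation Hoveyda–Grubbs catalyst, CH2Cl2, 40 °C) forms the E cinnamate under neutral conditions and gives 22.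

**Further compounds**

F1 | step 5 | ethyl 3-(4-bromo-2-iodophenoxy)-3-[3-methoxy-4-(methoxymethoxy)phenyl]-3-(4-methylbenzenesulfonyl)-2-oxopropanoate (racemic) | CCOC(=O)C(=O)C(Oc1ccc(Br)cc1I)(c1ccc(OCOC)c(OC)c1)S(=O)(=O)c1ccc(C)cc1
F2 | step 5 | ethyl 3-(4-bromo-2-iodophenoxy)-3-[3-methoxy-4-(methoxymethoxy)phenyl]-2-oxopropanoate (racemic) | CCOC(=O)C(=O)C(Oc1ccc(Br)cc1I)c1ccc(OCOC)c(OC)c1
F3 | step 7 | rac-(2R,3R)-7-bromo-3-[3-methoxy-4-(methoxymethoxy)phenyl]-2,3-dihydro-1,4-benzodioxine-2-carboxylic acid (cis racemate, both enantiomers written) | OC(=O)[C@@H]1Oc2cc(Br)ccc2O[C@@H]1c1ccc(OCOC)c(OC)c1.OC(=O)[C@H]1Oc2cc(Br)ccc2O[C@H]1c1ccc(OCOC)c(OC)c1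
F4 | step 7 | 1-phenylethan-1-aminium (2R,3R)-7-bromo-3-[3-methoxy-4-(methoxymethoxy)phenyl]-2,3-dihydro-1,4-benzodioxine-2-carboxylate (single amine enantiomer, its stereocentre left unspecified in the SMILES) | [O-]C(=O)[C@@H]1Oc2cc(Br)ccc2O[C@@H]1c1ccc(OCOC)c(OC)c1.CC([NH3+])c1ccccc1
F5 | step 13 | (2R,3R)-7-ethenyl-3-[3-methoxy-4-(methoxymethoxy)phenyl]-2,3-dihydro-1,4-benzodioxine-2-carboxylic acid | OC(=O)[C@@H]1Oc2cc(C=C)ccc2O[C@@H]1c1ccc(OCOC)c(OC)c1
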